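**Retrosynthetic overview**
1. Endgame at a C6 ketone: the axial 6β-acetate comes from α-face hydride delivery to C6=O; the 7α-OH and the C8=C9 alkene come together from α-hydroxylation of the linear dienolate of a labd-7-en-6-one.
2. Key disconnection C4–C5 and C9–C10: one Hg(II)-initiated cation–olefin bicyclization of an acyclic C20 tetraenol closes ring A, then ring B; C5, C9 and C10 are set by substrate control from the single C6 carbinol (allylic 1,3-strain).
3. The acyclic tetraenol is cut at C6–C7 into geranial (C1–C6, C10, C18–C20; its CHO carbon is C6) and a nerol-derived allylbarium (C7–C9, C11–C17; the 13Z alkene is bought); C6 is set by CBS reduction.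
4. C6 is thus used three times: as the union site, as the stereochemical relay, and as the ketone that activates C7 before it ends as the acetate-bearing carbon.

Key step: step 7

Remark: labdane numbering (C1–C20) is used for all compounds, including the acyclic ones; geranial is taken as purchased in isomerically pure 2E form.

**Step 1**
Reactants: 1 nerol [(2Z)-3,7-dimethylocta-2,6-dien-1-ol]
Product: 2 (2Z)-1-(tert-butyldimethylsilyloxy)-3,7-dimethylocta-2,6-diene
Conditions: TBSCl, imidazole, CH2Cl2, 0 °C → rt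
Reagents that add atoms: tert-butyldimethylsilyl chloride, CC(C)(C)[Si](C)(C)Cl
Why: Standard silyl ether formation at the primary allylic alcohol; no stereocentre is formed and the 2Z alkene is not touched.

**Step 2**
Reactants: 2 (2Z)-1-(tert-butyldimethylsilyloxy)-3,7-dimethylocta-2,6-diene
Product: 3 (2E,6Z)-8-(tert-butyldimethylsilyloxy)-2,6-dimethylocta-2,6-dien-1-ol
Conditions: SeO2 (0.3 equiv), t-BuOOH (3 equiv), salicylic acid (0.1 equiv), CH2Cl2, rt
Reagents that add atoms: tert-butyl hydroperoxide, CC(C)(C)OO (oxygen passed on by catalytic selenium dioxide, O=[Se]=O)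
Why: Sharpless-type SeO2/t-BuOOH allylic oxidation (ene reaction, then [2,3]-shift) should attack the E-methyl of the terminal isopropylidene group, because the other alkene is deactivated by its allylic silyloxy group, and the [2,3]-shift returns the E-alkene (C8=C9).

**Step 3**
Reactants: 3 (2E,6Z)-8-(tert-butyldimethylsilyloxy)-2,6-dimethylocta-2,6-dien-1-ol
Product: 5 (2E,6Z)-8-(tert-butyldimethylsilyloxy)-2,6-dimethylocta-2,6-dienyl chloride, via allylic mesylate 4 (not isolated)
Conditions: MsCl, Et3N, CH2Cl2, −40 °C; then LiCl, THF, 0 °C → rt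
Reagents that add atoms: lithium chloride, [Li+].[Cl-]
Why: Mesylation and SN2 displacement by chloride should give the primary allylic chloride without allylic transposition, so both alkene geometries are kept.

**Step 4**
Reactants: 5 (2E,6Z)-8-(tert-butyldimethylsilyloxy)-2,6-dimethylocta-2,6-dienyl chloride; 6 geranial [(2E)-3,7-dimethylocta-2,6-dienal]
Product: 8 rac-(2Z,6E,10E)-1-(tert-butyldimethylsilyloxy)-3,7,11,15-tetramethylhexadeca-2,6,10,14-tetraen-9-ol, via allylbarium chloride 7 (not isolated)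
Conditions: BaI2, lithium biphenylide (2 equiv), THF, rt (activated barium); 5, −78 °C; then 6, −78 °C; aq. NH4Cl
Reagents that add atoms: none
Why: Allylbarium reagents made at −78 °C add to aldehydes at their α-carbon with retention of the alkene geometry, and the β,β-disubstituted enal should take 1,2-addition; the new C6 carbinol is racemic and is corrected in steps 5 and 6.

**Step 5**
Reactants: 8 rac-(2Z,6E,10E)-1-(tert-butyldimethylsilyloxy)-3,7,11,15-tetramethylhexadeca-2,6,10,14-tetraen-9-ol
Product: 9 (2Z,6E,10E)-1-(tert-butyldimethylsilyloxy)-3,7,11,15-tetramethylhexadeca-2,6,10,14-tetraen-9-one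
Conditions: activated MnO2 (excess), CH2Cl2, rt
Reagents that add atoms: none
Why: MnO2 oxidation of the secondary allylic alcohol is neutral, which should keep the C8=C9 alkene on the other side of the ketone out of conjugation.

**Step 6**
Reactants: 9 (2Z,6E,10E)-1-(tert-butyldimethylsilyloxy)-3,7,11,15-tetramethylhexadeca-2,6,10,14-tetraen-9-one
Product: 10 (2Z,6E,9S,10E)-1-(tert-butyldimethylsilyloxy)-3,7,11,15-tetramethylhexadeca-2,6,10,14-tetraen-9-ol (the carbinol carbon is C6 of the labdane)
Conditions: (R)-Me-CBS (0.2 equiv), catecholborane (1.5 equiv), toluene, −78 °C; MeOH, then aq. NaOH wash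
Reagents that add atoms: none
Why: Corey–Bakshi–Shibata reduction, in which the alkenyl group acts as the large substituent, should give the (9S)-allylic alcohol with the (R)-catalyst, and catecholborane at −78 °C does not hydroborate the four alkenes.

**Step 7**
Reactants: 10 (2Z,6E,9S,10E)-1-(tert-butyldimethylsilyloxy)-3,7,11,15-tetramethylhexadeca-2,6,10,14-tetraen-9-ol
Product: 12 15-(tert-butyldimethylsilyloxy)labda-7,13Z-dien-6α-ol (normal labdane series: 5α-H, 9α-H, 10β-CH3), via C3 organomercury triflate 11 (not isolated)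
Conditions: Hg(OTf)2·PhNMe2 (1.3 equiv), MeNO2, −20 °C; then NaBH4, 3 M aq. NaOH, 0 °C
Reagents that add atoms: none
Why: Hg(II) adds to the terminal C3=C4 alkene, the only one that is neither internal nor deactivated by an allylic oxygen; the mercurinium ion is opened at C4 by C5 of the E-C5=C10 alkene (6-endo, ring A), the tertiary C10 cation is taken by C9 of the E-C8=C9 alkene (6-endo, ring B), the C8 cation loses a proton (mainly H7), and borohydride then replaces the equatorial C3–Hg bond by C3–H. The closest known reaction type is the mercury(II) triflate–amine induced cyclization of farnesyl- and geranylgeranyl-type polyenes, combined with the known relay of configuration from an allylic carbinol next to the attacking alkene in cation–olefin polycyclizations. Both rings close through a chair–chair array with anti addition across C5=C10, which gives the trans ring fusion (5α-H, 10β-CH3), and the E geometry of C8=C9 puts the side chain equatorial at C9. The absolute sense comes from C6: allylic 1,3-strain with the C20 methyl holds H6 in the alkene plane, so the C7 arm and the hydroxyl lie on opposite faces, ring B can form only on the C7 face, and the (S)-carbinol ends as the equatorial 6α-alcohol of the (5S,10S) series. The step needs initiation at C3=C4 and no ionisation of the allylic C6–OH, for which the amine-buffered, non-protic mercury reagent at −20 °C is chosen. It also needs to stop at the bicycle, which the 13Z geometry and the allylic silyloxy group of the last alkene should favour.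

**Step 8**
Reactants: 12 15-(tert-butyldimethylsilyloxy)labda-7,13Z-dien-6α-ol
Product: 13 15-(tert-butyldimethylsilyloxy)labda-7,13Z-dien-6-one
Conditions: Dess–Martin periodinane, pyridine, CH2Cl2, 0 °C → rt; then DBU (0.2 equiv), rt
Reagents that add atoms: none
Why: Dess–Martin oxidation of the secondary alcohol gives the enone, and DBU should move any Δ8(9) or Δ8(17) isomers from the termination of step 7 into conjugation, so that all material converges on one enone with the more stable trans ring fusion.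

**Step 9**
Reactants: 13 15-(tert-butyldimethylsilyloxy)labda-7,13Z-dien-6-one
Product: 15 15-(tert-butyldimethylsilyloxy)-7α-hydroxylabda-8,13Z-dien-6-one, via potassium dienolate 14 (not isolated)
Conditions: KOt-Bu (1.1 equiv), THF/t-BuOH 10:1, 0 °C, 1 h; −78 °C, 2-(phenylsulfonyl)-3-phenyloxaziridine (1.3 equiv); AcOH, −78 °C
Reagents that add atoms: 2-(phenylsulfonyl)-3-phenyloxaziridine (Davis oxaziridine), O=S(=O)(c1ccccc1)N1OC1c1ccccc1
Why: Under equilibrating conditions the enone should give the more substituted linear dienolate (loss of H9), which the Davis oxaziridine hydroxylates at its α-carbon C7 from the α-face, away from the axial C10 and 4β methyl groups (deconjugative α-hydroxylation); this sets C7 and places the alkene at C8=C9.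

**Step 10**
Reactants: 15 15-(tert-butyldimethylsilyloxy)-7α-hydroxylabda-8,13Z-dien-6-one
Product: 16 15-(tert-butyldimethylsilyloxy)-7α-(triethylsilyloxy)labda-8,13Z-dien-6-one
Conditions: TESOTf, 2,6-lutidine, CH2Cl2, −78 °C
Reagents that add atoms: triethylsilyl trifluoromethanesulfonate, CC[Si](CC)(CC)OS(=O)(=O)C(F)(F)F
Why: Silylation of the secondary α-ketol hydroxyl at low temperature should leave the base-sensitive C7 stereocentre untouched and mask O7 for the selective acetylation of O6.

**Step 11**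
Reactants: 16 15-(tert-butyldimethylsilyloxy)-7α-(triethylsilyloxy)labda-8,13Z-dien-6-one
Product: 18 6β-acetoxy-15-(tert-butyldimethylsilyloxy)-7α-(triethylsilyloxy)labda-8,13Z-diene, via aluminium 6β-alkoxide 17 (not isolated)
Conditions: DIBAL-H (1.3 equiv), CH2Cl2, −78 °C; then pyridine, DMAP, Ac2O, −78 → 0 °C
Reagents that add atoms: acetic anhydride, CC(=O)OC(C)=O
Why: The β-face of C6=O is shielded by the syn-axial C10 and 4β methyl groups, so hydride should arrive from the α-face and give the axial 6β-alkoxide, which is acetylated in the same flask (reduction–acylation of an aluminium alkoxide), so the hindered alcohol is never acylated in its neutral form.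

**Step 12**
Reactants: 18 6β-acetoxy-15-(tert-butyldimethylsilyloxy)-7α-(triethylsilyloxy)labda-8,13Z-diene
Product: 19 (13Z)-6β-acetoxylabda-8,13-diene-7α,15-diol [(5S,6S,7S,10S); CNP0183298.2]
Conditions: HF·pyridine, pyridine, THF, 0 °C → rt
Reagents that add atoms: none
Why: Buffered HF·pyridine should cleave both silyl ethers while the acetate stays in place, and it cannot migrate because O6 and O7 are trans-diaxial.

**Compound list**
1 | nerol, (2Z)-3,7-dimethylocta-2,6-dien-1-ol | CC(C)=CCC/C(C)=C\CO | starting material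
2 | (2Z)-1-(tert-butyldimethylsilyloxy)-3,7-dimethylocta-2,6-diene | CC(C)=CCC/C(C)=C\CO[Si](C)(C)C(C)(C)C | intermediate
3 | (2E,6Z)-8-(tert-butyldimethylsilyloxy)-2,6-dimethylocta-2,6-dien-1-ol | OC/C(C)=C/CC/C(C)=C\CO[Si](C)(C)C(C)(C)C | intermediate
4 | (2E,6Z)-8-(tert-butyldimethylsilyloxy)-2,6-dimethylocta-2,6-dienyl methanesulfonate | CS(=O)(=O)OC/C(C)=C/CC/C(C)=C\CO[Si](C)(C)C(C)(C)C | intermediate
5 | (2E,6Z)-8-(tert-butyldimethylsilyloxy)-2,6-dimethylocta-2,6-dienyl chloride | ClC/C(C)=C/CC/C(C)=C\CO[Si](C)(C)C(C)(C)C | intermediate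
6 | geranial, (2E)-3,7-dimethylocta-2,6-dienal | CC(C)=CCC/C(C)=C/C=O | starting material
7 | [(2E,6Z)-8-(tert-butyldimethylsilyloxy)-2,6-dimethylocta-2,6-dienyl]barium chloride | Cl[Ba]C/C(C)=C/CC/C(C)=C\CO[Si](C)(C)C(C)(C)C | intermediate
8 | rac-(2Z,6E,10E)-1-(tert-butyldimethylsilyloxy)-3,7,11,15-tetramethylhexadeca-2,6,10,14-tetraen-9-ol | CC(C)=CCC/C(C)=C/C(O)C/C(C)=C/CC/C(C)=C\CO[Si](C)(C)C(C)(C)C | intermediate
9 | (2Z,6E,10E)-1-(tert-butyldimethylsilyloxy)-3,7,11,15-tetramethylhexadeca-2,6,10,14-tetraen-9-one | CC(C)=CCC/C(C)=C/C(=O)C/C(C)=C/CC/C(C)=C\CO[Si](C)(C)C(C)(C)C | intermediate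
10 | (2Z,6E,9S,10E)-1-(tert-butyldimethylsilyloxy)-3,7,11,15-tetramethylhexadeca-2,6,10,14-tetraen-9-ol | CC(C)=CCC/C(C)=C/[C@@H](O)C/C(C)=C/CC/C(C)=C\CO[Si](C)(C)C(C)(C)C | intermediate
11 | 15-(tert-butyldimethylsilyloxy)-6α-hydroxylabda-7,13Z-dien-3β-ylmercury(II) triflate | O[C@H]1C=C(C)[C@H](CC/C(C)=C\CO[Si](C)(C)C(C)(C)C)[C@@]2(C)CC[C@H]([Hg]OS(=O)(=O)C(F)(F)F)C(C)(C)[C@H]12 | intermediate
12 | 15-(tert-butyldimethylsilyloxy)labda-7,13Z-dien-6α-ol (5α-H, 9α-H, 10β-CH3) | O[C@H]1C=C(C)[C@H](CC/C(C)=C\CO[Si](C)(C)C(C)(C)C)[C@@]2(C)CCCC(C)(C)[C@H]12 | intermediate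
13 | 15-(tert-butyldimethylsilyloxy)labda-7,13Z-dien-6-one | O=C1C=C(C)[C@H](CC/C(C)=C\CO[Si](C)(C)C(C)(C)C)[C@@]2(C)CCCC(C)(C)[C@H]12 | intermediate
14 | potassium 15-(tert-butyldimethylsilyloxy)labda-6,8,13Z-trien-6-olate | [K+].[O-]C1=CC(C)=C(CC/C(C)=C\CO[Si](C)(C)C(C)(C)C)[C@@]2(C)CCCC(C)(C)[C@H]12 | intermediate
15 | 15-(tert-butyldimethylsilyloxy)-7α-hydroxylabda-8,13Z-dien-6-one | O=C1[C@@H](O)C(C)=C(CC/C(C)=C\CO[Si](C)(C)C(C)(C)C)[C@@]2(C)CCCC(C)(C)[C@H]12 | intermediate
16 | 15-(tert-butyldimethylsilyloxy)-7α-(triethylsilyloxy)labda-8,13Z-dien-6-one | O=C1[C@@H](O[Si](CC)(CC)CC)C(C)=C(CC/C(C)=C\CO[Si](C)(C)C(C)(C)C)[C@@]2(C)CCCC(C)(C)[C@H]12 | intermediate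
17 | diisobutylaluminium 15-(tert-butyldimethylsilyloxy)-7α-(triethylsilyloxy)labda-8,13Z-dien-6β-olate | CC(C)C[Al](CC(C)C)O[C@@H]1[C@@H](O[Si](CC)(CC)CC)C(C)=C(CC/C(C)=C\CO[Si](C)(C)C(C)(C)C)[C@@]2(C)CCCC(C)(C)[C@H]12 | intermediate
18 | 6β-acetoxy-15-(tert-butyldimethylsilyloxy)-7α-(triethylsilyloxy)labda-8,13Z-diene | CC(=O)O[C@@H]1[C@@H](O[Si](CC)(CC)CC)C(C)=C(CC/C(C)=C\CO[Si](C)(C)C(C)(C)C)[C@@]2(C)CCCC(C)(C)[C@H]12 | intermediate
19 | (13Z)-6β-acetoxylabda-8,13-diene-7α,15-diol, (5S,6S,7S,10S) | CC(=O)O[C@@H]1[C@@H](O)C(C)=C(CC/C(C)=C\CO)[C@@]2(C)CCCC(C)(C)[C@H]12 | target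

**Step count**
Total step count: 12. Longest linear sequence: 12 steps (nerol 1 to 19); geranial 6 enters at step 4.

**Steps most likely to fail**

Step 7. The free allylic C6 hydroxyl may be lost, either by ionisation or by mercuration of C5=C10 followed by β-elimination. The first ring closure may be slow because the attacking alkene carries an allylic oxygen, the relay from C6 may be incomplete, and the cascade may run on through C13=C14. The fallback sets out from 10 and masks the carbinol as the triethylsilyl ether of 10 F1 (TESCl, imidazole). A bromonium-initiated bicyclization with BDSB (MeNO2, −25 °C) under the same A(1,3) control then gives 3β-bromo-6α-(triethylsilyloxy)-15-(tert-butyldimethylsilyloxy)labda-7,13Z-diene F2. Radical debromination (Bu3SnH, AIBN, benzene, 80 °C) leads to 6α-(triethylsilyloxy)-15-(tert-butyldimethylsilyloxy)labda-7,13Z-diene F3, and PPTS in MeOH at 0 °C removes the secondary TES group, which returns the route to 12.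

Step 9. Deprotonation may take place at the C17 methyl and not at C9, which would lead to the exocyclic alkene; the oxidant may approach from the β-face; and the α-ketol may isomerise or be oxidised further under the basic conditions. The fallback sets out from 13 and replaces the enolate oxidation by an ene reaction. Luche reduction (NaBH4, CeCl3, MeOH, α-face attack) gives 15-(tert-butyldimethylsilyloxy)labda-7,13Z-dien-6β-ol F4, and Ac2O/DMAP/Et3N gives 6β-acetoxy-15-(tert-butyldimethylsilyloxy)labda-7,13Z-diene F5. Photooxygenation (O2, tetraphenylporphyrin, hν, CH2Cl2, 0 °C) should add oxygen at C7 from the α-face with loss of the axial H9, to give 6β-acetoxy-7α-hydroperoxy-15-(tert-butyldimethylsilyloxy)labda-8,13Z-diene F6. PPh3 reduces it to 6β-acetoxy-15-(tert-butyldimethylsilyloxy)labda-8,13Z-dien-7α-ol F7, and HF·pyridine brings the route back at 19.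

Step 11. Hydride may be delivered from the β-face, anti to the axial C7–O bond, and the hindered aluminium alkoxide may be acylated incompletely. The fallback sets out from 15 and reduces before O7 is protected. NaBH4/CeCl3 in MeOH at −40 °C, with the small hydride guided by the free 7α-hydroxyl to the α-face, gives 15-(tert-butyldimethylsilyloxy)labda-8,13Z-diene-6β,7α-diol F8. TESCl/imidazole silylates only the less hindered O7 to give 15-(tert-butyldimethylsilyloxy)-7α-(triethylsilyloxy)labda-8,13Z-dien-6β-ol F9, and LiHMDS followed by AcCl in THF at −78 °C acylates the lithium alkoxide, which returns the route to 18.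

**Further compounds**
F1 | step 7 | (2Z,6E,9S,10E)-1-(tert-butyldimethylsilyloxy)-3,7,11,15-tetramethyl-9-(triethylsilyloxy)hexadeca-2,6,10,14-tetraene | CC(C)=CCC/C(C)=C/[C@@H](O[Si](CC)(CC)CC)C/C(C)=C/CC/C(C)=C\CO[Si](C)(C)C(C)(C)C
F2 | step 7 | 3β-bromo-6α-(triethylsilyloxy)-15-(tert-butyldimethylsilyloxy)labda-7,13Z-diene | CC[Si](CC)(CC)O[C@H]1C=C(C)[C@H](CC/C(C)=C\CO[Si](C)(C)C(C)(C)C)[C@@]2(C)CC[C@H](Br)C(C)(C)[C@H]12
F3 | step 7 | 6α-(triethylsilyloxy)-15-(tert-butyldimethylsilyloxy)labda-7,13Z-diene | CC[Si](CC)(CC)O[C@H]1C=C(C)[C@H](CC/C(C)=C\CO[Si](C)(C)C(C)(C)C)[C@@]2(C)CCCC(C)(C)[C@H]12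
F4 | step 9 | 15-(tert-butyldimethylsilyloxy)labda-7,13Z-dien-6β-ol | O[C@@H]1C=C(C)[C@H](CC/C(C)=C\CO[Si](C)(C)C(C)(C)C)[C@@]2(C)CCCC(C)(C)[C@H]12
F5 | step 9 | 6β-acetoxy-15-(tert-butyldimethylsilyloxy)labda-7,13Z-diene | CC(=O)O[C@@H]1C=C(C)[C@H](CC/C(C)=C\CO[Si](C)(C)C(C)(C)C)[C@@]2(C)CCCC(C)(C)[C@H]12
F6 | step 9 | 6β-acetoxy-7α-hydroperoxy-15-(tert-butyldimethylsilyloxy)labda-8,13Z-diene | CC(=O)O[C@@H]1[C@@H](OO)C(C)=C(CC/C(C)=C\CO[Si](C)(C)C(C)(C)C)[C@@]2(C)CCCC(C)(C)[C@H]12
F7 | step 9 | 6β-acetoxy-15-(tert-butyldimethylsilyloxy)labda-8,13Z-dien-7α-ol | CC(=O)O[C@@H]1[C@@H](O)C(C)=C(CC/C(C)=C\CO[Si](C)(C)C(C)(C)C)[C@@]2(C)CCCC(C)(C)[C@H]12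
F8 | step 11 | 15-(tert-butyldimethylsilyloxy)labda-8,13Z-diene-6β,7α-diol | O[C@@H]1[C@@H](O)C(C)=C(CC/C(C)=C\CO[Si](C)(C)C(C)(C)C)[C@@]2(C)CCCC(C)(C)[C@H]12
F9 | step 11 | 15-(tert-butyldimethylsilyloxy)-7α-(triethylsilyloxy)labda-8,13Z-dien-6β-ol | O[C@@H]1[C@@H](O[Si](CC)(CC)CC)C(C)=C(CC/C(C)=C\CO[Si](C)(C)C(C)(C)C)[C@@]2(C)CCCC(C)(C)[C@H]12
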